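Both 3-methylbut-2-enyl chains are cut at their C1''–C2'' bond (ArCH2–CH=), which reduces the target to a daidzein core with one-carbon electrophiles on C6 and C8 of ring A, the two carbons ortho to the C7 hydroxyl. That hydroxyl directs a double Mannich aminomethylation, so the regiochemistry is settled before any metal is used. The key step then joins both benzylic chlorides to an isobutenylboronate in one twofold Suzuki–Miyaura coupling and delivers each prenyl group complete and unbranched. Its precursor is the 6,8-bis(chloromethyl)isoflavone with O7 masked as an ethyl carbonate and O4' as a tert-butyldimethylsilyl ether; a single basic methanolysis then frees both phenols.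

Key step: step 4

Remark on the chemistry: isoflavone numbering is used (ring A = C4a, C5 to C8, C8a; ring C = the pyranone with O1, C2, C3, C4; ring B = the primed 3-aryl ring; prenyl carbons doubly primed). The target has no stereocentre and no alkene geometry to control.

Step 1
Reactants: 1 daidzein; 2 tert-butyl(chloro)dimethylsilane
Product: 4 7-hydroxy-4'-(tert-butyldimethylsilyloxy)isoflavone, via daidzein dipotassium salt 3 (not isolated)
Conditions: KOtBu (2.05 equiv), DMF, 0 °C, 20 min; then TBSCl (1.0 equiv), 0 °C → rt; aq. NH4Cl
Reagents that add atoms: tert-butyl(chloro)dimethylsilane, CC(C)(C)[Si](C)(C)Cl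
Why: Regioselective O-silylation of a bis-phenoxide: the ring-B oxide is the conjugate base of the less acidic phenol (the 7-OH is a vinylogous carboxylic acid through C4=O), so it is the more nucleophilic oxygen and also the thermodynamic resting place of silicon, since an O7 silyl ether can hand its silyl group on to a free 4'-oxide.

Step 2
Reactants: 4 7-hydroxy-4'-(tert-butyldimethylsilyloxy)isoflavone; 5 bis(dimethylamino)methane
Product: 7 6,8-bis[(dimethylamino)methyl]-7-hydroxy-4'-(tert-butyldimethylsilyloxy)isoflavone, via C8 mono-Mannich base 6 (not isolated)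
Conditions: CH2(NMe2)2 (6 equiv), 1,4-dioxane, reflux under N2
Reagents that add atoms: bis(dimethylamino)methane, CN(C)CN(C)C
Why: Twofold phenol Mannich aminomethylation with an aminal as iminium source: the acidic 7-OH protonates the aminal and the iminium ion is delivered to the ortho carbons of ring A, C8 first and then C6, while ring B, now a silyl ether without a free OH, should not react.

Step 3
Reactants: 7 6,8-bis[(dimethylamino)methyl]-7-hydroxy-4'-(tert-butyldimethylsilyloxy)isoflavone; 8 ethyl chloroformate
Product: 10 6,8-bis(chloromethyl)-7-(ethoxycarbonyloxy)-4'-(tert-butyldimethylsilyloxy)isoflavone, via O7 ethyl carbonate of the diamine 9 (not isolated)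
Conditions: ClCO2Et (6 equiv), KHCO3 (3 equiv), 1,2-dichloroethane, 0 °C → 60 °C
Reagents that add atoms: ethyl chloroformate, CCOC(=O)Cl
Why: Chloroformate cleavage of tertiary benzylic amines (von Braun-type dealkylation) after O-acylation of the phenol: each NMe2 group is N-acylated to an acylammonium chloride whose chloride attacks the benzylic carbon in preference to a methyl group, releasing ethyl dimethylcarbamate, while KHCO3 takes up the HCl from the O-acylation so that neither amine is parked as its hydrochloride.

Step 4
Reactants: 10 6,8-bis(chloromethyl)-7-(ethoxycarbonyloxy)-4'-(tert-butyldimethylsilyloxy)isoflavone; 11 4,4,5,5-tetramethyl-2-(2-methylprop-1-enyl)-1,3,2-dioxaborolane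
Product: 12 7-(ethoxycarbonyloxy)-6,8-bis(3-methylbut-2-enyl)-4'-(tert-butyldimethylsilyloxy)isoflavone
Conditions: 11 (3 equiv), Pd(PPh3)4 (10 mol %), anhydrous powdered K3PO4 (6 equiv), degassed 1,4-dioxane, 85 °C
Reagents that add atoms: 4,4,5,5-tetramethyl-2-(2-methylprop-1-enyl)-1,3,2-dioxaborolane, CC(C)=CB1OC(C)(C)C(C)(C)O1
Why: Zerovalent palladium adds oxidatively to each benzylic C–Cl bond, and the resulting benzylpalladium chloride (divalent palladium) cannot lose a beta hydrogen because the carbon next to the metal-bearing CH2 is a fully substituted ring carbon. Phosphate-assisted transmetalation of the alkenyl pinacol boronate and reductive elimination then form the C(sp3)–C(sp2) bond, and the cycle runs a second time at the other chloromethyl group; the closest known reaction type is the Suzuki–Miyaura coupling of benzylic halides with alkenylboronic esters. No ring is closed and no stereocentre arises, and the new alkene carries two identical methyl groups, so no geometric isomer exists. Because the prenyl carbons arrive as an sp2 boron reagent bound through C2'', a branched 1,1-dimethylallyl isomer cannot form, and the sites C6 and C8 were fixed earlier by the C7 oxygen. The selectivity needed is coupling at carbon in preference to ionisation of an ortho-(chloromethyl)phenoxide to an ortho-quinone methide or O-benzylation; the O7 ethyl carbonate and the 4'-silyl ether keep both phenols masked, and the anhydrous, fluoride-free, non-nucleophilic base should leave both groups in place.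

Step 5
Reactants: 12 7-(ethoxycarbonyloxy)-6,8-bis(3-methylbut-2-enyl)-4'-(tert-butyldimethylsilyloxy)isoflavone
Product: 14 7,4'-dihydroxy-6,8-bis(3-methylbut-2-enyl)isoflavone (6,8-diprenyldaidzein), via 4'-O-silyl diprenyl phenol 13 (not isolated)
Conditions: K2CO3 (3 equiv), MeOH/THF (3:1), rt → 40 °C; then aq. NH4Cl
Reagents that add atoms: none
Why: Base-mediated transesterification and desilylation: methoxide should cleave the aryl ethyl carbonate rapidly to the 7-phenoxide and then attack silicon of the aryl silyl ether, both leaving groups being phenoxides, while the prenyl alkenes, which could cyclise onto O7 under acid, are inert to base.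

Compound list
1 | daidzein (7,4'-dihydroxyisoflavone) | O=c1c(-c2ccc(O)cc2)coc2cc(O)ccc12 | starting material
2 | tert-butyl(chloro)dimethylsilane (TBSCl) | CC(C)(C)[Si](C)(C)Cl | starting material
3 | daidzein dipotassium salt (7,4'-bis-phenoxide, formed in the flask) | [K+].[K+].O=c1c(-c2ccc([O-])cc2)coc2cc([O-])ccc12 | intermediate
4 | 7-hydroxy-4'-(tert-butyldimethylsilyloxy)isoflavone | CC(C)(C)[Si](C)(C)Oc1ccc(-c2coc3cc(O)ccc3c2=O)cc1 | intermediate
5 | bis(dimethylamino)methane | CN(C)CN(C)C | starting material
6 | 8-[(dimethylamino)methyl]-7-hydroxy-4'-(tert-butyldimethylsilyloxy)isoflavone (formed in the flask) | CN(C)Cc1c(O)ccc2c(=O)c(-c3ccc(O[Si](C)(C)C(C)(C)C)cc3)coc12 | intermediate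
7 | 6,8-bis[(dimethylamino)methyl]-7-hydroxy-4'-(tert-butyldimethylsilyloxy)isoflavone | CN(C)Cc1cc2c(=O)c(-c3ccc(O[Si](C)(C)C(C)(C)C)cc3)coc2c(CN(C)C)c1O | intermediate
8 | ethyl chloroformate | CCOC(=O)Cl | starting material
9 | 6,8-bis[(dimethylamino)methyl]-7-(ethoxycarbonyloxy)-4'-(tert-butyldimethylsilyloxy)isoflavone (formed in the flask) | CCOC(=O)Oc1c(CN(C)C)cc2c(=O)c(-c3ccc(O[Si](C)(C)C(C)(C)C)cc3)coc2c1CN(C)C | intermediate
10 | 6,8-bis(chloromethyl)-7-(ethoxycarbonyloxy)-4'-(tert-butyldimethylsilyloxy)isoflavone | CCOC(=O)Oc1c(CCl)cc2c(=O)c(-c3ccc(O[Si](C)(C)C(C)(C)C)cc3)coc2c1CCl | intermediate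
11 | 4,4,5,5-tetramethyl-2-(2-methylprop-1-enyl)-1,3,2-dioxaborolane | CC(C)=CB1OC(C)(C)C(C)(C)O1 | starting material
12 | 7-(ethoxycarbonyloxy)-6,8-bis(3-methylbut-2-enyl)-4'-(tert-butyldimethylsilyloxy)isoflavone | CCOC(=O)Oc1c(CC=C(C)C)cc2c(=O)c(-c3ccc(O[Si](C)(C)C(C)(C)C)cc3)coc2c1CC=C(C)C | intermediate
13 | 7-hydroxy-6,8-bis(3-methylbut-2-enyl)-4'-(tert-butyldimethylsilyloxy)isoflavone (formed in the flask) | CC(C)=CCc1cc2c(=O)c(-c3ccc(O[Si](C)(C)C(C)(C)C)cc3)coc2c(CC=C(C)C)c1O | intermediate
14 | 7,4'-dihydroxy-6,8-bis(3-methylbut-2-enyl)isoflavone (6,8-diprenyldaidzein, CNP0238765.0) | CC(C)=CCc1cc2c(=O)c(-c3ccc(O)cc3)coc2c(CC=C(C)C)c1O | target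

Total step count: 5
Longest linear sequence: 5 steps (1 to 14)

Steps most likely to fail

Step 4. The O7 carbonate may be lost early, after which chloride expulsion next to the phenoxide would give an ortho-quinone methide and oligomers. Transmetalation under anhydrous phosphate may also be slow, so that the benzylpalladium intermediates homocouple or are reduced. The fallback reverses the polarity of the same two bonds and needs no base. From 10, zinc insertion into both benzylic C–Cl bonds (Zn dust, LiCl, THF, 25 °C) should give 6,8-bis[(chlorozincio)methyl]-7-(ethoxycarbonyloxy)-4'-(tert-butyldimethylsilyloxy)isoflavone F1. A twofold Negishi coupling of F1 with 1-bromo-2-methylprop-1-ene (Pd(PPh3)4, THF, 25 to 40 °C) then comes back to the route at 12. Since the benzylic carbons are then nucleophilic, loss of chloride toward a quinone methide is no longer possible.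

Step 2. The second aminomethylation at C6 may stall, because ring A is deactivated by the pyranone and the phenol proton is tied up by the first Mannich base. Prolonged heating may also cause loss of dimethylamine toward an ortho-quinone methide. The fallback replaces electrophilic substitution by iminium with halogenation and cross-coupling. From 4, iodination of both positions ortho to the free 7-OH (N-iodosuccinimide, 2.2 equiv, MeCN, rt) should give 6,8-diiodo-7-hydroxy-4'-(tert-butyldimethylsilyloxy)isoflavone F2. A twofold Stille coupling of F2 with tributyl[(dimethylamino)methyl]stannane (Pd(PPh3)4, toluene, 100 °C) then installs both CH2NMe2 groups and comes back to the route at 7.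

Step 1. Site selectivity of the monosilylation may be incomplete, with silicon ending up on O7 or on both oxygens, or the silyl group may scramble during work-up. The fallback protects both phenols and then differentiates them by selective deprotection. From 1, exhaustive silylation (TBSCl 2.5 equiv, imidazole, DMF, rt) should give 7,4'-bis(tert-butyldimethylsilyloxy)isoflavone F3. The O7 silyl ether of F3 is a vinylogous silyl ester with the better phenoxide leaving group, so brief methanolysis (K2CO3 0.2 equiv, MeOH/CH2Cl2, 0 °C) should cleave it selectively and come back to the route at 4.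

Further compounds
F1 | step 4 | 6,8-bis[(chlorozincio)methyl]-7-(ethoxycarbonyloxy)-4'-(tert-butyldimethylsilyloxy)isoflavone | CCOC(=O)Oc1c(C[Zn]Cl)cc2c(=O)c(-c3ccc(O[Si](C)(C)C(C)(C)C)cc3)coc2c1C[Zn]Cl
F2 | step 2 | 6,8-diiodo-7-hydroxy-4'-(tert-butyldimethylsilyloxy)isoflavone | Oc1c(I)cc2c(=O)c(-c3ccc(O[Si](C)(C)C(C)(C)C)cc3)coc2c1I
F3 | step 1 | 7,4'-bis(tert-butyldimethylsilyloxy)isoflavone | CC(C)(C)[Si](C)(C)Oc1ccc(-c2coc3cc(O[Si](C)(C)C(C)(C)C)ccc3c2=O)cc1
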